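**Strategy.** Ring A, the bromo-dimethylcyclohexanol, is cut into two three-carbon pieces, CH2–C(OH)–CH2 and CH2–CHBr–CMe2. Its carbinol carbon and its CHBr carbon lie para to each other, so a ketone at the later CHBr carbon turns both neighbours (CH2 and CMe2) into nucleophiles, while an exocyclic methylene at the later carbinol carbon turns both of its CH2 neighbours into allylic electrophiles. The key step therefore joins the dianion of methyl 4-methyl-3-oxopentanoate and 3-chloro-2-(chloromethyl)prop-1-ene in a one-pot (3+3) annulation. The ring is then made chiral, extended to a propargylic bromide and joined to a Birch-derived keto ester; gold closes cyclopentene and lactone, and both bromides come from ketones.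

Key step: step 1

The enantiomer of the chiral ammonium phase-transfer catalyst that favours the (S) quaternary centre of 14, as shown by a test alkylation, is used in step 8.

Step 1
Reactants: 1 methyl 4-methyl-3-oxopentanoate; 2 3-chloro-2-(chloromethyl)prop-1-ene
Product: 4 methyl 3,3-dimethyl-5-methylidene-2-oxocyclohexane-1-carboxylate (racemic), via open-chain allylic chloride 3 (not isolated)
Conditions: NaH, THF, 0 °C; n-BuLi, 0 °C; 2 (1.0 equiv), −78 → 0 °C; then Pd(PPh3)4 (3 mol %), 45 °C
Reagents that add atoms: none
Why: The dianion of 1 is alkylated at its terminal, tertiary carbanion by one allylic chloride of 2, which makes the CMe2–CH2 bond and leaves the stabilised keto ester anion of 3; zerovalent palladium then ionises the second allylic chloride and the soft enolate carbon closes the ring, which makes the CH–CH2 bond. The closest known reaction types are the γ-alkylation of β-keto ester dianions and the intramolecular Tsuji–Trost allylation, together a formal (3+3) annulation of a 1,3-dinucleophile with a 2-methylenepropane-1,3-diyl dielectrophile. The six-membered ring closes by 6-exo attack on a terminus of the π-allyl unit (6-exo-tet if chloride is displaced directly), and both termini give the same product. The only new stereocentre, the ester-bearing CH of 4, forms as a racemate and is erased in step 2. The step needs terminal before internal alkylation, secured by the higher reactivity of the terminal carbanion of the dianion and by one equivalent of 2, and C- over O-cyclisation, secured by the reversible palladium-mediated allylation.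

Step 2
Reactants: 4 methyl 3,3-dimethyl-5-methylidene-2-oxocyclohexane-1-carboxylate
Product: 5 2,2-dimethyl-4-methylidenecyclohexan-1-one
Conditions: LiCl, H2O, DMSO, 150 °C
Reagents that add atoms: none
Why: Krapcho dealkoxycarbonylation, in which chloride demethylates the ester and the β-keto carboxylate loses CO2, should leave the isolated alkene untouched and removes the stereocentre of 4.

Step 3
Reactants: 5 2,2-dimethyl-4-methylidenecyclohexan-1-one
Product: 6 (1R)-2,2-dimethyl-4-methylidenecyclohexan-1-ol
Conditions: (S)-2-methyl-CBS-oxazaborolidine (20 mol %), catecholborane, toluene, −78 → −40 °C; aqueous NaOH work-up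
Reagents that add atoms: none
Why: Corey–Bakshi–Shibata reduction, in which the quaternary side acts as the large and the CH2 side as the small group, should give the (R)-carbinol with the (S)-catalyst, and catecholborane at low temperature spares the 1,1-disubstituted alkene.

Step 4
Reactants: 6 (1R)-2,2-dimethyl-4-methylidenecyclohexan-1-ol
Product: 7 (3S,6R)-5,5-dimethyl-1-oxaspiro[2.5]octan-6-ol
Conditions: VO(acac)2 (5 mol %), t-BuOOH, NaOAc, toluene, 23 °C
Reagents that add atoms: tert-butyl hydroperoxide, CC(C)(C)OO
Why: Vanadium-catalysed hydroxyl-directed epoxidation of a bishomoallylic alcohol: the vanadate ester reaches the exocyclic alkene only in the chair with axial OH, in which the other alkene face is also blocked by the axial methyl group, so oxygen should be delivered cis to the OH and set the spiro centre (S).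

Step 5
Reactants: 7 (3S,6R)-5,5-dimethyl-1-oxaspiro[2.5]octan-6-ol; 8 3-bromoprop-1-yne
Product: 9 (1R,4R)-1-(4-bromobut-2-yn-1-yl)-3,3-dimethylcyclohexane-1,4-diol
Conditions: 8 (3.2 equiv), n-BuLi (3.1 equiv), THF, −90 °C; BF3·OEt2; then 7, −78 °C; aqueous work-up
Reagents that add atoms: none
Why: Yamaguchi–Hirao alkynylation: the BF3-activated epoxide is opened by the alkynyl nucleophile at its CH2 carbon in an SN2 reaction, which leaves the tertiary C–O stereocentre untouched (the first equivalent of acetylide is spent on the free OH).

Step 6
Reactants: 9 (1R,4R)-1-(4-bromobut-2-yn-1-yl)-3,3-dimethylcyclohexane-1,4-diol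
Product: 10 (1R,4R)-1-(4-bromobut-2-yn-1-yl)-3,3-dimethyl-1,4-bis(triethylsilyloxy)cyclohexane
Conditions: TESOTf (2.4 equiv), 2,6-lutidine, CH2Cl2, −78 → 0 °C
Reagents that add atoms: triethylsilyl trifluoromethanesulfonate, CC[Si](CC)(CC)OS(=O)(=O)C(F)(F)F
Why: Silylation with a silyl triflate masks both hydroxyl groups for the enolate alkylation of step 8 and the tertiary one for the gold step, where a free homopropargylic OH would add to the alkyne.

Step 7
Reactants: 11 methyl 2-methoxy-5-methylbenzoate
Product: 13 methyl 3-methyl-6-oxocyclohex-2-ene-1-carboxylate, via dihydro enol ether 12 (not isolated)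
Conditions: Li, NH3, THF, t-BuOH (1.5 equiv), −78 °C; NH4Cl; then 1 M HCl, THF, 0 °C
Reagents that add atoms: water, O
Why: Birch reduction: the ester directs 1,4-reduction so that OMe and Me stay on the two remaining double bonds, and protonation at the ester carbon followed by enol ether hydrolysis should give the β-keto ester with its alkene in the β,γ-position.

Step 8
Reactants: 13 methyl 3-methyl-6-oxocyclohex-2-ene-1-carboxylate; 10 (1R,4R)-1-(4-bromobut-2-yn-1-yl)-3,3-dimethyl-1,4-bis(triethylsilyloxy)cyclohexane
Product: 14 methyl (1S)-1-{4-[(1R,4R)-3,3-dimethyl-1,4-bis(triethylsilyloxy)cyclohexyl]but-2-yn-1-yl}-3-methyl-6-oxocyclohex-2-ene-1-carboxylate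
Conditions: homochiral N-spiro bis(binaphthyl)ammonium bromide bearing 3,4,5-trifluorophenyl groups (3 mol %, enantiomer as required for 14), Cs2CO3, toluene, −20 °C
Reagents that add atoms: none
Why: Asymmetric phase-transfer alkylation of a cyclic β-keto ester: the enolate is paired with the chiral ammonium ion, which shields one face, so the propargylic bromide should be taken up by SN2 at the doubly activated carbon and set the quaternary centre (S) under catalyst control.

Step 9
Reactants: 14 alkylated keto ester
Product: 16 cyclopentene-fused keto lactone (bis-TES ether), via tertiary hydroxy ester 15 (not isolated)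
Conditions: [(t-Bu)2P(o-biphenyl)Au(NCMe)]SbF6 (3 mol %), H2O (10 equiv), 1,4-dioxane, 23 °C; then pyridinium p-toluenesulfonate, 40 °C
Reagents that add atoms: water, O
Why: Gold-catalysed 5-endo hydroxycyclisation of a 1,5-enyne: monovalent gold activates the alkyne, the CH end of the trisubstituted alkene attacks it on the face of its own tether (cis ring fusion) and water opens the cyclopropyl gold carbene at the tertiary carbon from the opposite face, which places the new hydroxyl cis to the ester so that it lactonises; both new stereocentres follow from the quaternary centre.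

Step 10
Reactants: 16 cyclopentene-fused keto lactone (bis-TES ether)
Product: 17 saturated tricyclic keto lactone (bis-TES ether)
Conditions: [Ir(cod)(PCy3)(py)]PF6 (5 mol %), H2 (1 atm), CH2Cl2, 23 °C
Reagents that add atoms: none
Why: Homogeneous hydrogenation should add H2 to the cyclopentene from its convex face, the side of the ring-fusion hydrogen and of the lactone carbonyl that can bind iridium, so that the CH2 link ends on the concave face over the six-membered ring.

Step 11
Reactants: 17 saturated tricyclic keto lactone (bis-TES ether)
Product: 19 diketo lactone with free tertiary alcohol, via desilylated diol 18 (not isolated)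
Conditions: CrO3, H2SO4, H2O, acetone, 0 °C
Reagents that add atoms: none
Why: Jones oxidation: the aqueous acid cleaves both silyl ethers and chromic acid oxidises the secondary alcohol of ring A, while the tertiary alcohol, the lactone and the ketone remain.

Step 12
Reactants: 19 diketo lactone with free tertiary alcohol
Product: 21 bis(alkenyl bromide), via bis(silylhydrazone) 20 (not isolated)
Conditions: t-BuMe2SiNHNHSiMe2t-Bu, Sc(OTf)3 (1 mol %), CHCl3, 55 °C; then Br2, 2-tert-butyl-1,1,3,3-tetramethylguanidine, CH2Cl2, 0 → 23 °C
Reagents that add atoms: bromine, BrBr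
Why: N-silyl hydrazone variant of the Barton alkenyl halide synthesis: bromine oxidises each hydrazone to a diazo compound and then to an α-bromo cation, which loses the only available α-proton because each ketone has a quaternary carbon on its other side.

Step 13
Reactants: 21 bis(alkenyl bromide)
Product: 22 target dibromo lactone CNP0282702.1
Conditions: Co(acac)2, t-BuOOH, Et3SiH, 1,4-cyclohexadiene, n-PrOH, 23 °C
Reagents that add atoms: none
Why: Hydrogen-atom-transfer hydrogenation of alkenyl halides: a cobalt hydride adds H to the CH end of each alkenyl bromide and the α-bromo radical takes the second hydrogen from 1,4-cyclohexadiene in the axial direction; in ring A the chair is fixed by the equatorial CH2 link, so Br should end equatorial and cis to OH, and in the lactone ring an axial Br would clash with the axial cyclopentane carbon, so Br should again end equatorial.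

**Compound list**

1 | methyl 4-methyl-3-oxopentanoate | COC(=O)CC(=O)C(C)C | starting material
2 | 3-chloro-2-(chloromethyl)prop-1-ene | C=C(CCl)CCl | starting material
3 | methyl 6-(chloromethyl)-4,4-dimethyl-3-oxohept-6-enoate | COC(=O)CC(=O)C(C)(C)CC(=C)CCl | intermediate
4 | methyl 3,3-dimethyl-5-methylidene-2-oxocyclohexane-1-carboxylate (racemic) | COC(=O)C1CC(=C)CC(C)(C)C1=O | intermediate
5 | 2,2-dimethyl-4-methylidenecyclohexan-1-one | C=C1CCC(=O)C(C)(C)C1 | intermediate
6 | (1R)-2,2-dimethyl-4-methylidenecyclohexan-1-ol | C=C1CC[C@@H](O)C(C)(C)C1 | intermediate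
7 | (3S,6R)-5,5-dimethyl-1-oxaspiro[2.5]octan-6-ol | CC1(C)C[C@]2(CO2)CC[C@H]1O | intermediate
8 | 3-bromoprop-1-yne | BrCC#C | starting material
9 | (1R,4R)-1-(4-bromobut-2-yn-1-yl)-3,3-dimethylcyclohexane-1,4-diol | CC1(C)C[C@](O)(CC#CCBr)CC[C@H]1O | intermediate
10 | (1R,4R)-1-(4-bromobut-2-yn-1-yl)-3,3-dimethyl-1,4-bis(triethylsilyloxy)cyclohexane | CC1(C)C[C@](O[Si](CC)(CC)CC)(CC#CCBr)CC[C@H]1O[Si](CC)(CC)CC | intermediate
11 | methyl 2-methoxy-5-methylbenzoate | COC(=O)c1cc(C)ccc1OC | starting material
12 | methyl 2-methoxy-5-methylcyclohexa-2,5-diene-1-carboxylate | COC(=O)C1C=C(C)CC=C1OC | intermediate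
13 | methyl 3-methyl-6-oxocyclohex-2-ene-1-carboxylate | COC(=O)C1C=C(C)CCC1=O | intermediate
14 | methyl (1S)-1-{4-[(1R,4R)-3,3-dimethyl-1,4-bis(triethylsilyloxy)cyclohexyl]but-2-yn-1-yl}-3-methyl-6-oxocyclohex-2-ene-1-carboxylate | COC(=O)[C@@]1(CC#CC[C@]2(O[Si](CC)(CC)CC)CC[C@@H](O[Si](CC)(CC)CC)C(C)(C)C2)C=C(C)CCC1=O | intermediate
15 | cyclopentene-fused keto ester with tertiary OH cis to the ester (bis-TES ether) | CC1(C)C[C@](O[Si](CC)(CC)CC)(CC2=CC[C@@]3(C(=O)OC)C(=O)CC[C@](C)(O)[C@@H]23)CC[C@H]1O[Si](CC)(CC)CC | intermediate
16 | cyclopentene-fused keto lactone (lactone from the angular carboxyl to the methyl-bearing carbon; bis-TES ether) | CC1(C)C[C@](O[Si](CC)(CC)CC)(CC2=CC[C@@]34C(=O)O[C@@](C)(CCC3=O)[C@@H]24)CC[C@H]1O[Si](CC)(CC)CC | intermediate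
17 | saturated tricyclic keto lactone (bis-TES ether) | CC1(C)C[C@](O[Si](CC)(CC)CC)(C[C@H]2CC[C@@]34C(=O)O[C@@](C)(CCC3=O)[C@@H]24)CC[C@H]1O[Si](CC)(CC)CC | intermediate
18 | keto lactone with free secondary and tertiary alcohols | CC1(C)C[C@](O)(C[C@H]2CC[C@@]34C(=O)O[C@@](C)(CCC3=O)[C@@H]24)CC[C@H]1O | intermediate
19 | diketo lactone with free tertiary alcohol | CC1(C)C[C@](O)(C[C@H]2CC[C@@]34C(=O)O[C@@](C)(CCC3=O)[C@@H]24)CCC1=O | intermediate
20 | bis(tert-butyldimethylsilylhydrazone) of 19 | CC1(C)C[C@](O)(C[C@H]2CC[C@@]34C(=O)O[C@@](C)(CCC3=NN[Si](C)(C)C(C)(C)C)[C@@H]24)CCC1=NN[Si](C)(C)C(C)(C)C | intermediate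
21 | bis(alkenyl bromide) | CC1(C)C[C@](O)(C[C@H]2CC[C@@]34C(=O)O[C@@](C)(CC=C3Br)[C@@H]24)CC=C1Br | intermediate
22 | CNP0282702.1 | CC1(C)C[C@](O)(C[C@H]2CC[C@@]34C(=O)O[C@@](C)(CC[C@H]3Br)[C@@H]24)CC[C@H]1Br | target

**Count.** Total steps: 13. Longest linear sequence: 12 (steps 1–6 and 8–13).

**Steps most likely to fail**

1. Step 13. The α-bromo radical in the lactone ring may take up hydrogen too slowly on its crowded upper face, over which the CH2 link lies, so that reduction from below or loss of bromine competes. The fallback sets out from 17, where the lactone-ring ketone is the only ketone, and replaces hydrogen delivery to a bromo radical by bromine delivery to an alkyl radical, which has to come from the open lower face. KN(SiMe3)2 and PhNTf2 should give the enol triflate F1. Pd(OAc)2, PPh3, Bu3N and HCO2H should reduce it to the cyclohexene F2. Hydrobromination by hydrogen atom transfer (Co(acac)2, t-BuOOH, Et3SiH, TsBr) should add H at the CH remote from the quaternary carbon and Br to the resulting radical to give the equatorial lactone-ring bromide F3. Jones oxidation as in step 11 should give the bromo keto alcohol F4, and the hydrazone and bromine sequence of step 12 the ring A alkenyl bromide F5. The reduction of step 13, now on unhindered ring A alone, comes back to the route at 22.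

2. Step 9. Hydration of the gold-bound alkyne, or its capture by a carbonyl oxygen, may outrun attack of the alkene. The fallback sets out from 14 and separates C–C bond formation from oxygen capture. Water-free cycloisomerisation with PtCl2 (5 mol %) in toluene at 80 °C should give the bicyclo[3.1.0]hexene F6. Camphorsulfonic acid in wet CH2Cl2 should then protonate its alkene; the cyclopropylcarbinyl cation opens to the tertiary cation, which the ester captures from the opposite face. The route is rejoined at 16.

3. Step 8. Facial discrimination in the ammonium enolate ion pair may be poor for a methyl ester, or O-alkylation may compete. The fallback sets out from 13 and moves the chirality into a covalently bound auxiliary. Condensation with tert-butyl valinate (enantiomer chosen for the required face; cat. TsOH, toluene, reflux) should give the enamino ester F7. Deprotonation with LiN(i-Pr)2 and alkylation with 10 in the solvent system that leads to the (S) centre, followed by aqueous acid hydrolysis, comes back to the route at 14.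

**Further compounds**

F1 | step 13 | enol triflate of 17 at the lactone-ring ketone | CC1(C)C[C@](O[Si](CC)(CC)CC)(C[C@H]2CC[C@@]34C(=O)O[C@@](C)(CC=C3OS(=O)(=O)C(F)(F)F)[C@@H]24)CC[C@H]1O[Si](CC)(CC)CC
F2 | step 13 | cyclohexene lactone (bis-TES ether) | CC1(C)C[C@](O[Si](CC)(CC)CC)(C[C@H]2CC[C@@]34C(=O)O[C@@](C)(CC=C3)[C@@H]24)CC[C@H]1O[Si](CC)(CC)CC
F3 | step 13 | lactone-ring bromide (bis-TES ether) | CC1(C)C[C@](O[Si](CC)(CC)CC)(C[C@H]2CC[C@@]34C(=O)O[C@@](C)(CC[C@H]3Br)[C@@H]24)CC[C@H]1O[Si](CC)(CC)CC
F4 | step 13 | bromo keto alcohol | CC1(C)C[C@](O)(C[C@H]2CC[C@@]34C(=O)O[C@@](C)(CC[C@H]3Br)[C@@H]24)CCC1=O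
F5 | step 13 | ring A alkenyl bromide | CC1(C)C[C@](O)(C[C@H]2CC[C@@]34C(=O)O[C@@](C)(CC[C@H]3Br)[C@@H]24)CC=C1Br
F6 | step 9 | bicyclo[3.1.0]hexene keto ester (bis-TES ether) | COC(=O)[C@@]12C=C[C@@]3(C[C@]4(O[Si](CC)(CC)CC)CC[C@@H](O[Si](CC)(CC)CC)C(C)(C)C4)[C@@H]1[C@@]3(C)CCC2=O
F7 | step 8 | enamino ester of 13 with tert-butyl valinate (auxiliary stereocentre left unspecified in the SMILES) | COC(=O)C1=C(NC(C(C)C)C(=O)OC(C)(C)C)CCC(C)=C1
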